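If you want the chain length of this flask before anything is integrated, reckon on one clock, the free monomer a chain has seen.

free monomer 0.79 M; protic impurity 0.158 M; pre-initiator 40 mM; time 2.5 min

    free monomer + initiator → living end + monomer in chains (k1 = 0.016 /M/s)
    free monomer + living end → monomer in chains + living end, rate k2*[living end]*[free monomer] (k2 = 1.0 /M/s)
    protic impurity + free monomer → quenched substrate (k3 = 1.5 /M/s)
    pre-initiator ⇌ initiator (K4 = 0.42, k4 = 0.24 /s)

- whether the average number of monomer units in a chain (chains begun, living or dead) reaches 100 by 2.5 min (yes / no)
- average number of monomer units in a chain (chains begun, living or dead) at 2.5 min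

- the average divides the monomer in chains by the number of chains begun, living and dead together
- run time (flask): 2.5 min

1. The protic impurity has a half-life of 0.58 s against a run of 2.5 min, so you may take its 0.158 M of free monomer at the start, leaving 632 mM usable.

2. The pre-initiator, the resting state of the initiator, relaxes with a half-life of 0.854 s, so initiator stands near 11.8 mM.

3. Now compare rates at one moment. Growth per start is k2·(living end)/(k1·(initiator)), and free monomer cancels. Living ends gather as k1·(initiator)·E, with E the exposure, so the ratio drifts up as k2·E. A chain begun midway has seen E/2, so the average is 1 + k2·E/2.

4. Flat monomer would give E = 94.8 M·s. But in this reckoning the 632 mM of usable monomer is used up at an exposure ceiling of 81.7 M·s, so monomer must fall. Then E = ceiling·tanh(t/τ), with τ = ceiling/usable = 2.15 min. That gives 67.1 M·s, the quantity to carry: the exposure, free monomer summed over time up to the reading.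

5. The average is 34.5. At the ceiling this reckoning gives 41.9, less than 100, so my answer to the first question is no.

6. The weak link is the flat initiator, since x = 0.318, a third of the pre-initiator charge, would be spent. Early starts then weigh more, and the growth part gains a factor 1 + x/6, so I commit to 36.3.

The forecast says no and 36.7 (34.5 to 39), above my figure, and holds that “The impurity is gone within a few seconds”.

The flask gives no and 36.7. In this flask the quenching step ran first, half its turnover done by 0.621 s, and quenched substrate stood at 20.0% at 0.250 min. Growth then ran with half its turnover done by 1.44 min, leaving free monomer at 29.2% at 2.50 min. In the neighbour with 0.32 M of free monomer, 162 mM is usable, exposure is 21.8 M·s, and the rule gives 12.1. That neighbour reads 12.0.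

(The numbers of this flask are made up; the rest is arithmetic.)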